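**Retrosynthetic overview**
1. The C1–C(=O) bond is cut last: a ring-A aryllithium (C1, between two OMOM groups) adds to 3-(methoxymethoxy)benzaldehyde, followed by oxidation and loss of three MOM groups; ring B is bought.
2. Ring A, the only ring built, comes from a benzannulation: a siloxyalkyne supplies C3 and C2, a 4-prenyl-3-siloxycyclobutenone supplies C4, C1, C6 and C5. A ketene–alkyne [2+2] makes C3–C4 and C1–C2, and a 6π closure makes C4–C5.
3. The siloxyalkyne is the O-silylated Kowalski ynolate of the ester obtained by cleaving the C1=C2 alkene of (R)-limonene; the cyclobutenone is the [2+2] adduct of prenylketene and (triisopropylsiloxy)ethyne.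
4. Feature used: ring A is hexasubstituted (C1 aroyl, C2/C6 OH, C3 side chain, C4 OMe, C5 prenyl), and C3–C1'–C2'–C3'–C4'–C5' is C2–C3–C4–C5–C6–C1 of (R)-limonene, so the single stereocentre C2' (R) is limonene C4 and never becomes a reacting centre.

Key step: step 10

Remark: ring-A locants are those of the target throughout; C2' is R with the spatial arrangement of C4 in (R)-(+)-limonene; (triisopropylsiloxy)ethyne 16 is assumed to be accessible from acetylene by the acetylide-oxidation route used for substituted 1-siloxyalkynes.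

Step 1
Reactants: 1 (R)-(+)-limonene
Product: 2 (4R)-limonene 1,2-oxide (cis/trans mixture at C1/C2)
Conditions: mCPBA (1.0 equiv), NaHCO3, CH2Cl2, 0 °C
Reagents that add atoms: m-chloroperbenzoic acid, O=C(OO)c1cccc(Cl)c1
Why: The Prilezhaev epoxidation should be selective for the more electron-rich trisubstituted ring alkene over the isopropenyl group; the C1/C2 epoxide centres form as a mixture that does not matter because both carbons become carbonyls in step 2, and C4 is untouched.

Step 2
Reactants: 2 (4R)-limonene 1,2-oxide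
Product: 4 (3R)-3-isopropenyl-6-oxoheptanal, via limonene diol 3 (not isolated)
Conditions: H5IO6 (1.2 equiv), THF–H2O, 0 °C → rt
Reagents that add atoms: water, O
Why: Periodic acid should hydrate the epoxide to the diol and cleave it in the same flask (Malaprade glycol cleavage), leaving the isopropenyl group alone and turning limonene C4 into a centre β to the aldehyde that cannot enolise.

Step 3
Reactants: 4 (3R)-3-isopropenyl-6-oxoheptanal
Product: 5 (3R)-3-isopropenyl-6-oxoheptanoic acid
Conditions: NaClO2, NaH2PO4, 2-methyl-2-butene, t-BuOH–H2O, rt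
Reagents that add atoms: sodium chlorite, [Na+].[O-]Cl=O
Why: The Pinnick oxidation should convert only the aldehyde, with 2-methyl-2-butene taking up the hypochlorous acid so that the isopropenyl group and the methyl ketone survive.

Step 4
Reactants: 5 (3R)-3-isopropenyl-6-oxoheptanoic acid
Product: 6 methyl (3R)-3-isopropenyl-6-oxoheptanoate
Conditions: MeI, K2CO3, DMF, rt
Reagents that add atoms: iodomethane, CI
Why: SN2 O-alkylation of the carboxylate under carbonate is too weakly basic to enolise the ketone and cannot reach the β-stereocentre.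

Step 5
Reactants: 6 methyl (3R)-3-isopropenyl-6-oxoheptanoate
Product: 7 methyl (3R)-3-isopropenyl-6-methylhept-6-enoate
Conditions: Ph3PCH3Br, KOt-Bu, THF, 0 °C; then 6, 0 °C → rt
Reagents that add atoms: methyltriphenylphosphonium bromide, C[P+](c1ccccc1)(c1ccccc1)c1ccccc1.[Br-]
Why: In this Wittig methylenation the non-stabilised ylide should add to the methyl ketone far faster than to the ester, and the stereocentre (β to the ester, γ to the ketone) is not acidic.

Step 6
Reactants: 7 methyl (3R)-3-isopropenyl-6-methylhept-6-enoate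
Product: 10 (R)-4-isopropenyl-7-methyl-1-(triisopropylsiloxy)oct-7-en-1-yne, via dibromomethyl ketone 8 (not isolated), via lithium ynolate 9 (not isolated)
Conditions: CH2Br2, LiTMP, THF, −78 °C; then 7; LiHMDS; n-BuLi, −78 → 0 °C; i-Pr3SiCl, −78 °C → rt
Reagents that add atoms: dibromomethane, BrCBr; chlorotriisopropylsilane, CC(C)[Si](Cl)(C(C)C)C(C)C; n-butyllithium, [Li]CCCC (supplies only the lithium of 9)
Why: In the Kowalski sequence dibromomethyllithium is acylated by the ester, the enolate of ketone 8 undergoes bromine–lithium exchange and 1,2-shift to ynolate 9 with loss of LiBr, and the bulky silyl chloride should trap 9 on oxygen; the isolated alkenes and the stereocentre are inert to the bases below 0 °C.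

Step 7
Reactants: 11 5-methylhex-4-enoic acid
Product: 12 5-methylhex-4-enoyl chloride
Conditions: (COCl)2, DMF (cat.), CH2Cl2, 0 °C → rt
Reagents that add atoms: oxalyl chloride, O=C(Cl)C(=O)Cl
Why: Acid chloride formation by Vilsmeier-type activation proceeds at or below room temperature with gaseous by-products, conditions under which the trisubstituted alkene should persist.

Step 8
Reactants: 13 acetylene
Product: 16 (triisopropylsiloxy)ethyne, via lithium acetylide 14 (not isolated), via lithium ethynolate 15 (not isolated)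
Conditions: n-BuLi, THF, −78 °C; t-BuOOLi (from t-BuOOH, LiHMDS), −78 → −10 °C; i-Pr3SiOTf, −78 °C
Reagents that add atoms: n-butyllithium, [Li]CCCC (supplies only the lithium of 14 and 15); tert-butyl hydroperoxide, CC(C)(C)OO; triisopropylsilyl trifluoromethanesulfonate, CC(C)[Si](OS(=O)(=O)C(F)(F)F)(C(C)C)C(C)C
Why: Monolithium acetylide should be oxidised at carbon by the lithium peroxide (electrophilic oxygen transfer, the usual conversion of a terminal alkyne into an ynolate), and the hard, bulky silyl triflate should silylate ynolate 15 on oxygen.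

Step 9
Reactants: 12 5-methylhex-4-enoyl chloride; 16 (triisopropylsiloxy)ethyne
Product: 18 4-(3-methylbut-2-enyl)-3-(triisopropylsiloxy)cyclobut-2-en-1-one (racemic), via prenylketene 17 (not isolated)
Conditions: Et3N, Et2O, rt, 12 added over 4 h; then 35 °C
Reagents that add atoms: none
Why: Dehydrochlorination gives aldoketene 17, whose carbonyl carbon is attacked by the CH terminus of the ynol ether in a regiospecific thermal ketene–ynol ether [2+2] cycloaddition, slow addition keeping 17 dilute against dimerisation; the C4 centre forms racemic and is destroyed in step 10.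

Step 10
Reactants: 10 (R)-4-isopropenyl-7-methyl-1-(triisopropylsiloxy)oct-7-en-1-yne; 18 4-(3-methylbut-2-enyl)-3-(triisopropylsiloxy)cyclobut-2-en-1-one
Product: 23 2-[(2R)-2-isopropenyl-5-methylhex-5-enyl]-6-(3-methylbut-2-enyl)-3,5-bis(triisopropylsiloxy)phenol, via siloxyvinylketene 19 (not isolated), via vinylcyclobutenone 20 (not isolated), via dienylketene 21 (not isolated), via cyclohexadienone 22 (not isolated)
Conditions: 18 (1.5 equiv), toluene (0.5 M), degassed, sealed tube, 80 → 110 °C
Reagents that add atoms: none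
Why: Heating opens 18 (4π, cleavage of the C(=O)–CH(prenyl) bond with the prenyl group turning outwards) to siloxyvinylketene 19; the CH2-bearing carbon of ynol ether 10 attacks the ketene carbonyl carbon and the [2+2] cycloaddition gives 20 (ring-A bonds C3–C4 and C1–C2), which opens (4π) to dienylketene 21, closes by 6π electrocyclisation (C4–C5) to 22 and enolises to phenol 23. This is the Danheiser benzannulation of a cyclobutenone with a trialkylsiloxyalkyne, and the same thermal sequence is believed to operate when 3-alkoxycyclobutenones meet 1-alkynyl ethers to give 3,5-dialkoxyphenols. Ring A is the only ring closed, by an intermolecular ketene–alkyne [2+2] followed by a thermal disrotatory 6π electrocyclisation of the dienylketene and aromatisation by tautomerism. No stereocentre is made that survives, since the sp3 centres of 20 and 22 become aromatic carbons, and C2' sits two bonds from the nearest reacting atom under neutral, aprotic heating. The step needs the [2+2] regiochemistry, which the polarity of ynol ether (β-carbon nucleophilic) and ketene (carbonyl carbon electrophilic) fixes so that the free OH appears at C4, the silyl ethers at C2 and C6 and the only ring H at C1; it also needs the ketene to choose the ynol ether over the three unactivated alkenes, which the far higher nucleophilicity of the ynol ether secures.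

Step 11
Reactants: 23 phenol from step 10
Product: 24 2-[(2R)-2-isopropenyl-5-methylhex-5-enyl]-6-(3-methylbut-2-enyl)-3,5-bis(triisopropylsiloxy)anisole
Conditions: NaH, MeI, THF–DMF, 0 °C → rt
Reagents that add atoms: iodomethane, CI
Why: Williamson methylation of the only free phenol (C4–OH); the silyl ethers sit meta to it, so no silyl migration can blur the differentiation of the three oxygens.

Step 12
Reactants: 24 anisole bis(silyl ether)
Product: 25 4-[(2R)-2-isopropenyl-5-methylhex-5-enyl]-5-methoxy-6-(3-methylbut-2-enyl)benzene-1,3-diol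
Conditions: TBAF (2.5 equiv), THF, 0 °C; aq. NH4Cl
Reagents that add atoms: none
Why: Fluoride cleaves both aryl silyl ethers under neutral to mildly basic conditions that do not touch the alkenes or the methyl ether.

Step 13
Reactants: 25 resorcinol
Product: 26 1-methoxy-3,5-bis(methoxymethoxy)-2-[(2R)-2-isopropenyl-5-methylhex-5-enyl]-6-(3-methylbut-2-enyl)benzene
Conditions: MOMCl (3 equiv), i-Pr2NEt (4 equiv), CH2Cl2, 0 °C → rt
Reagents that add atoms: chloromethyl methyl ether, COCCl
Why: O-Alkylation of both phenols should give the bis-MOM ether, installed because aryl OTIPS groups do not direct lithiation whereas two OMOM groups do so cooperatively.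

Step 14
Reactants: 27 3-hydroxybenzaldehyde
Product: 28 3-(methoxymethoxy)benzaldehyde
Conditions: MOMCl, i-Pr2NEt, CH2Cl2, 0 °C → rt
Reagents that add atoms: chloromethyl methyl ether, COCCl
Why: The same phenol O-alkylation; the aldehyde is not affected by the amine base.

Step 15
Reactants: 26 bis-MOM ether; 28 3-(methoxymethoxy)benzaldehyde
Product: 30 {4-methoxy-2,6-bis(methoxymethoxy)-3-[(2R)-2-isopropenyl-5-methylhex-5-enyl]-5-(3-methylbut-2-enyl)phenyl}[3-(methoxymethoxy)phenyl]methanol (carbinol epimers), via aryllithium 29 (not isolated)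
Conditions: n-BuLi (1.2 equiv), THF, 0 °C, 1 h; then 28, −78 → 0 °C; aq. NH4Cl
Reagents that add atoms: n-butyllithium, [Li]CCCC (supplies only the lithium of 29)
Why: Directed ortho-metalation should remove the only ring hydrogen (C1), which lies between two cooperating OMOM groups and is kinetically preferred over the benzylic CH2 groups, and aryllithium 29 adds to the aldehyde; the new carbinol centre is uncontrolled and is erased in step 16.

Step 16
Reactants: 30 diaryl carbinol
Product: 31 {4-methoxy-2,6-bis(methoxymethoxy)-3-[(2R)-2-isopropenyl-5-methylhex-5-enyl]-5-(3-methylbut-2-enyl)phenyl}[3-(methoxymethoxy)phenyl]methanone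
Conditions: Dess–Martin periodinane, NaHCO3, CH2Cl2, rt
Reagents that add atoms: none
Why: Dess–Martin oxidation of the secondary diaryl carbinol under buffered, non-acidic conditions should give the benzophenone without touching the alkenes or acetals.

Step 17
Reactants: 31 tris-MOM benzophenone
Product: 32 target, (R)-[2,6-dihydroxy-4-methoxy-3-(2-isopropenyl-5-methylhex-5-enyl)-5-(3-methylbut-2-enyl)phenyl](3-hydroxyphenyl)methanone
Conditions: aq. HCl (3 M, cat.), MeOH–THF, rt
Reagents that add atoms: none
Why: Acid-catalysed acetal exchange with methanol removes the three MOM groups, the two flanking the ketone being activated by chelation, and dilute acid at room temperature should be too mild for the phenols to add to the prenyl or isopropenyl alkenes.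

**Compound list**
1 | (R)-(+)-limonene | CC1=CC[C@@H](CC1)C(C)=C | starting material
2 | (4R)-limonene 1,2-oxide (cis/trans) | CC12OC1C[C@@H](CC2)C(C)=C | intermediate
3 | (4R)-p-menth-8-ene-1,2-diol | CC1(O)C(O)C[C@@H](CC1)C(C)=C | intermediate (not isolated)
4 | (3R)-3-isopropenyl-6-oxoheptanal | CC(=O)CC[C@H](CC=O)C(=C)C | intermediate
5 | (3R)-3-isopropenyl-6-oxoheptanoic acid | CC(=O)CC[C@H](CC(=O)O)C(=C)C | intermediate
6 | methyl (3R)-3-isopropenyl-6-oxoheptanoate | CC(=O)CC[C@H](CC(=O)OC)C(=C)C | intermediate
7 | methyl (3R)-3-isopropenyl-6-methylhept-6-enoate | C=C(C)CC[C@H](CC(=O)OC)C(=C)C | intermediate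
8 | (4R)-1,1-dibromo-4-isopropenyl-7-methyloct-7-en-2-one | C=C(C)CC[C@H](CC(=O)C(Br)Br)C(=C)C | intermediate (not isolated)
9 | lithium (R)-4-isopropenyl-7-methyloct-7-en-1-yn-1-olate | C=C(C)CC[C@H](CC#C[O-])C(=C)C.[Li+] | intermediate (not isolated)
10 | (R)-4-isopropenyl-7-methyl-1-(triisopropylsiloxy)oct-7-en-1-yne | C=C(C)CC[C@H](CC#CO[Si](C(C)C)(C(C)C)C(C)C)C(=C)C | intermediate (key-step precursor)
11 | 5-methylhex-4-enoic acid | CC(C)=CCCC(=O)O | starting material
12 | 5-methylhex-4-enoyl chloride | CC(C)=CCCC(=O)Cl | intermediate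
13 | acetylene | C#C | starting material
14 | lithium acetylide | [Li]C#C | intermediate (not isolated)
15 | lithium ethynolate | [Li+].[O-]C#C | intermediate (not isolated)
16 | (triisopropylsiloxy)ethyne | C#CO[Si](C(C)C)(C(C)C)C(C)C | intermediate
17 | prenylketene (5-methylhexa-1,4-dien-1-one) | CC(C)=CCC=C=O | intermediate (not isolated)
18 | 4-(3-methylbut-2-enyl)-3-(triisopropylsiloxy)cyclobut-2-en-1-one (racemic) | O=C1C=C(O[Si](C(C)C)(C(C)C)C(C)C)C1CC=C(C)C | intermediate (key-step precursor)
19 | (3Z)-7-methyl-3-(triisopropylsiloxy)octa-1,3,6-trien-1-one | O=C=C/C(O[Si](C(C)C)(C(C)C)C(C)C)=C/CC=C(C)C | intermediate (not isolated)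
20 | 2-[(2R)-2-isopropenyl-5-methylhex-5-enyl]-4-[(1Z)-5-methyl-1-(triisopropylsiloxy)hexa-1,4-dienyl]-3-(triisopropylsiloxy)cyclobut-2-en-1-one (C4 epimers) | O=C1C(C[C@@H](CCC(C)=C)C(C)=C)=C(O[Si](C(C)C)(C(C)C)C(C)C)C1/C(O[Si](C(C)C)(C(C)C)C(C)C)=C/CC=C(C)C | intermediate (not isolated)
21 | dienylketene from 4π opening of 20 | O=C=C(C[C@@H](CCC(C)=C)C(C)=C)/C(O[Si](C(C)C)(C(C)C)C(C)C)=C\C(O[Si](C(C)C)(C(C)C)C(C)C)=C\CC=C(C)C | intermediate (not isolated)
22 | 2-[(2R)-2-isopropenyl-5-methylhex-5-enyl]-6-(3-methylbut-2-enyl)-3,5-bis(triisopropylsiloxy)cyclohexa-2,4-dien-1-one (C6 epimers) | O=C1C(C[C@@H](CCC(C)=C)C(C)=C)=C(O[Si](C(C)C)(C(C)C)C(C)C)C=C(O[Si](C(C)C)(C(C)C)C(C)C)C1CC=C(C)C | intermediate (not isolated)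
23 | 2-[(2R)-2-isopropenyl-5-methylhex-5-enyl]-6-(3-methylbut-2-enyl)-3,5-bis(triisopropylsiloxy)phenol | C=C(C)CC[C@H](Cc1c(O)c(CC=C(C)C)c(O[Si](C(C)C)(C(C)C)C(C)C)cc1O[Si](C(C)C)(C(C)C)C(C)C)C(=C)C | intermediate (key-step product)
24 | methyl ether of 23 | C=C(C)CC[C@H](Cc1c(OC)c(CC=C(C)C)c(O[Si](C(C)C)(C(C)C)C(C)C)cc1O[Si](C(C)C)(C(C)C)C(C)C)C(=C)C | intermediate
25 | 4-[(2R)-2-isopropenyl-5-methylhex-5-enyl]-5-methoxy-6-(3-methylbut-2-enyl)benzene-1,3-diol | C=C(C)CC[C@H](Cc1c(OC)c(CC=C(C)C)c(O)cc1O)C(=C)C | intermediate
26 | bis(methoxymethyl) ether of 25 | C=C(C)CC[C@H](Cc1c(OC)c(CC=C(C)C)c(OCOC)cc1OCOC)C(=C)C | intermediate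
27 | 3-hydroxybenzaldehyde | O=Cc1cccc(O)c1 | starting material
28 | 3-(methoxymethoxy)benzaldehyde | COCOc1cccc(C=O)c1 | intermediate
29 | C1-lithio derivative of 26 | C=C(C)CC[C@H](Cc1c(OC)c(CC=C(C)C)c(OCOC)c([Li])c1OCOC)C(=C)C | intermediate (not isolated)
30 | diaryl carbinol (epimers at the carbinol carbon) | C=C(C)CC[C@H](Cc1c(OC)c(CC=C(C)C)c(OCOC)c(C(O)c2cccc(OCOC)c2)c1OCOC)C(=C)C | intermediate
31 | tris-MOM benzophenone | C=C(C)CC[C@H](Cc1c(OC)c(CC=C(C)C)c(OCOC)c(C(=O)c2cccc(OCOC)c2)c1OCOC)C(=C)C | intermediate
32 | CNP0139402.2 | C=C(C)CC[C@H](Cc1c(O)c(C(=O)c2cccc(O)c2)c(O)c(CC=C(C)C)c1OC)C(=C)C | target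

**Step count and risks**
Total: 17 steps. Longest linear sequence: 13 steps (1–6, 10–13, 15–17).

Steps most likely to fail:

1. Step 10 (benzannulation). The vinylogous silyl ester 18 may open slowly, and siloxyvinylketene 19 may be diverted (dimerisation, hydrogen shift from its allylic CH2, loss of the enol silyl group) before the ynol ether captures it. Fallback, setting out from 16 and 10 and returning at 23: the prenyl group is left out of the annulation and added afterwards. Ketene (from pyrolysis of diketene) is passed into 16 to give 3-(triisopropylsiloxy)cyclobut-2-en-1-one F1. F1 and 10 are heated in toluene to 2-[(2R)-2-isopropenyl-5-methylhex-5-enyl]-3,5-bis(triisopropylsiloxy)phenol F2, whose vinylketene has an unsubstituted terminus. F2 is O-alkylated with tert-butyl 2-methylbut-3-en-2-yl carbonate and Pd(PPh3)4 to the 1,1-dimethylallyl ether F3. Aromatic Claisen rearrangement (toluene, 120 °C) should then place the prenyl group on the only free ortho carbon, C5, giving 23.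

2. Step 8 (parent siloxyethyne). Monolithium acetylide may disproportionate before it is oxidised, the unhindered ynolate may be silylated on carbon, and the volatile product may polymerise on isolation. Fallback, setting out from 12 and returning at 18, which makes 16 unnecessary: 12 is dehydrochlorinated with Et3N in the presence of excess commercial ethoxyethyne to give 3-ethoxy-4-(3-methylbut-2-enyl)cyclobut-2-en-1-one F4. The ethyl group is then exchanged for triisopropylsilyl with i-Pr3SiOTf and NaI in MeCN (O-silylation of the vinylogous ester carbonyl, SN2 removal of ethyl by iodide). Because C4 is bonded to both oxygenated ring carbons, either oxygen may carry silicon and the product is 18.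

3. Step 17 (acidic removal of MOM groups). The freed phenols may add to the prenyl or isopropenyl alkene under acid (chroman formation) before the ring-B acetal is cleaved. Fallback, setting out from 25 and 27 and returning at 32, with fluoride-labile acetals instead: 25 and SEMCl/i-Pr2NEt give the bis-SEM ether F5, and 27 gives 3-{[2-(trimethylsilyl)ethoxy]methoxy}benzaldehyde F6. Lithiation of F5 with n-BuLi and addition to F6 give the carbinol F7, and Dess–Martin oxidation gives the ketone F8. TBAF in THF–DMPU at 60 °C then removes the three SEM groups without acid to give 32.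

**Further compounds**
F1 | step 10 | 3-(triisopropylsiloxy)cyclobut-2-en-1-one | O=C1C=C(O[Si](C(C)C)(C(C)C)C(C)C)C1
F2 | step 10 | 2-[(2R)-2-isopropenyl-5-methylhex-5-enyl]-3,5-bis(triisopropylsiloxy)phenol | C=C(C)CC[C@H](Cc1c(O)cc(O[Si](C(C)C)(C(C)C)C(C)C)cc1O[Si](C(C)C)(C(C)C)C(C)C)C(=C)C
F3 | step 10 | 2-methylbut-3-en-2-yl ether of F2 | C=C(C)CC[C@H](Cc1c(OC(C)(C)C=C)cc(O[Si](C(C)C)(C(C)C)C(C)C)cc1O[Si](C(C)C)(C(C)C)C(C)C)C(=C)C
F4 | step 8 | 3-ethoxy-4-(3-methylbut-2-enyl)cyclobut-2-en-1-one (racemic) | CCOC1=CC(=O)C1CC=C(C)C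
F5 | step 17 | bis[2-(trimethylsilyl)ethoxymethyl] ether of 25 | C=C(C)CC[C@H](Cc1c(OC)c(CC=C(C)C)c(OCOCC[Si](C)(C)C)cc1OCOCC[Si](C)(C)C)C(=C)C
F6 | step 17 | 3-{[2-(trimethylsilyl)ethoxy]methoxy}benzaldehyde | C[Si](C)(C)CCOCOc1cccc(C=O)c1
F7 | step 17 | tris-SEM diaryl carbinol (epimers at the carbinol carbon) | C=C(C)CC[C@H](Cc1c(OC)c(CC=C(C)C)c(OCOCC[Si](C)(C)C)c(C(O)c2cccc(OCOCC[Si](C)(C)C)c2)c1OCOCC[Si](C)(C)C)C(=C)C
F8 | step 17 | tris-SEM benzophenone | C=C(C)CC[C@H](Cc1c(OC)c(CC=C(C)C)c(OCOCC[Si](C)(C)C)c(C(=O)c2cccc(OCOCC[Si](C)(C)C)c2)c1OCOCC[Si](C)(C)C)C(=C)C
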